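## The problem

Arthonioic acid is a depside. Ring A, a 2,4-dihydroxy-6-(2-oxoheptyl)benzoyl unit, is esterified through its C1 carboxyl carbon to O4 of ring B, a 2-methoxy-6-(2-oxoheptyl)benzoic acid. The molecule has no stereocentre, so the task is one of regiochemistry and chemoselectivity. Two tetrasubstituted benzene rings must be built with the right 1,2,4,6 pattern, and the ring B oxygens must be told apart: O2 is methylated and O4 is acylated, whereas both ring A oxygens are free. The ester between the rings is the hard bond. Its carbonyl is flanked on ring A by the C2 oxygen and by the C6 side-chain CH2, so acylating a phenol with the ring A acid is slow. An activated ring A acid can also escape by enol lactonisation of its own 2-oxoheptyl ketone to an isocoumarin. Once made, the aryl ester is an active ester and will not tolerate hydroxide, alkoxide or amines. Each benzylic ketone sits ortho to a carboxyl derivative and can close onto it, under acid to an isocoumarin and under base to a naphthalene-1,3-diol. The electron-rich free acid of ring B loses CO2 in hot acid. Both ketones therefore have to be masked or introduced late, and the last unmasking has to be neutral. The feature that opens a short route is that on ring A the depside carbonyl carbon (on C1), the side-chain CH2 (on C6) and an oxygen (on C2) sit on three neighbouring ring carbons. That is the pattern left when a 3-alkoxyaryne inserts into a CH2–C(=O) bond, with the carbon nucleophile meta to the oxygen and the acyl group between the two.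

## Retrosynthesis

**Endgame (24 ⇐ 23 ⇐ 22 ⇐ 21).** The last cut is at the three O–benzyl bonds of 23, two ring A ethers and the ring B ester. Hydrogenolysis is neutral and leaves the depside ester and both ketones alone. The ring B ketone of 23 is traced to the dioxolane of 22, so that acid meets the molecule while the ring B carboxyl is still an ester. The ring A C(=O)–pentyl bond of 22 is cut back to the Weinreb amide 21. A Weinreb amide is the least electrophilic acyl group that still gives a ketone in one step, and that is what the key step needs. The forward steps ask for pentyl addition at the amide in the presence of two di-ortho-substituted benzoate esters, and for ketal hydrolysis without enol lactonisation.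

**Key disconnection (21 ⇐ 13 + 18, through aryne 19).** Two ring A bonds are cut together, C6–CH2 and C1–C(=O). The neighbouring cut, at the ester C–O bond, would require acylation of phenol 10 by a 2,6-disubstituted benzoic acid, which is the slow step described above. Cutting on the carbon side makes the depside carbonyl the ester carbon of an unhindered aryl malonate, 13. Ring A then reduces to the silyl triflate 18, a phloroglucinol derivative. The forward reaction must add the malonate carbon at the aryne carbon remote from the flanking benzyloxy group, must transfer the aryloxycarbonyl group and not the amide carbonyl, and must keep the ring B phenoxide attached.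

**Malonate half-amide (13 ⇐ 10 + 12; 12 ⇐ 11).** The ester C–O bond between O4 of ring B and the malonyl carbon is cut. Here the acyl partner is unhindered, so a carbodiimide esterification of phenol 10 with acid 12 is enough. The C–N bond of 12 is cut back to Meldrum's acid 11, which an amine opens to a malonic half-amide in one step.

**Ring B protecting groups (10 ⇐ 9 ⇐ 8 ⇐ 7 ⇐ 6).** The ring B acid must end as a benzyl ester so that it falls with the ring A ethers, and O4 must be free. The benzyl ester of 10 is cut to the hydroxy acid 9, the free phenol of 9 to the benzyl ether 8, and the acid of 8 to the methyl ester 7. This order puts the only harsh step, saponification of a hindered ester, on a molecule with no aryl ester and with the ketone already held as the dioxolane 7. The ketal is traced to ketone 6. It is needed three times: against base in the saponification, against fluoride and aryne in the key step, and against the Grignard reagent.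

**Ring B side chain (6 ⇐ 3 + 5; 3 ⇐ 2 ⇐ 1; 5 ⇐ 4).** The CH2–C(=O) bond of the oxoheptyl chain is cut to the benzylic anion of toluate 3 and Weinreb amide 5. The ring carbon pattern of ring B is then bought with methyl orsellinate 1. The two O-alkyl bonds of 3 are cut in turn: the methyl ether back to 2 and the benzyl ether back to 1. The hydrogen bond from the 2-hydroxyl to the ester tells the two hydroxyls of 1 apart without a directing step. Amide 5 comes from hexanoyl chloride 4.

**Aryne precursor (18 ⇐ 16 through 17; 16 ⇐ 15 ⇐ 14).** The S–O bond of the triflate and the C–Si bond are cut to the O-silyl bromophenol 16. Halogen–lithium exchange and a 1,3 silyl shift from oxygen to carbon give phenolate 17, which is triflated in the same flask. Compound 16 comes from bromophenol 15, and 15 from 3,5-bis(benzyloxy)phenol 14. The forward steps ask for bromination ortho, not para, to the free hydroxyl.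

## Roads not taken

**Alternative 1:** Ring B is built from acyclic pieces. The cut is at C1–C6 and C2–C3 of ring B. In the forward step dibenzyl malonate A3 adds to the enone A2, and the methyl ketone enolate so formed closes onto one ester to give the cyclohexanedione A1. The trans relationship in A1 is of no consequence because both centres vanish on aromatisation. Its merits are real. The benzyl ester is present from the start, so the saponification and re-esterification of steps 6 to 8 disappear. The ketal-protected chain is in place before the ring exists, so no lateral metalation is needed. The weak points lie after the key step. A1 is a cyclic vinylogous acid, and O-alkylation of such systems favours the less hindered C4 oxygen, which is the one that must stay free for the depside bond; the C2 oxygen, next to the ester, is the one that needs the methyl group. An oxidative aromatisation is also needed. In A2 the ketal carbon is attached to the gamma carbon of the enone, so gamma deprotonation can open the dioxolane by vinylogous elimination under the alkoxide conditions. A2 itself takes several steps to make, so the count to phenol 10 is not clearly lower. Above all, this road stops at 10 and leaves the hindered ester and the ring A chain unsolved. The chosen plan buys the ring B pattern with 1, where the hydrogen bond already differentiates the oxygens, and spends its one inventive step on the bond that is actually difficult.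

**Alternative 2:** Both CH2–C(=O) bonds of the side chains are cut at once. The bis(chloromethyl) depside A5 and two molecules of hexanoyl chloride 4 would be joined by nickel-catalysed reductive coupling with zinc as the reductant, giving the diacetate tert-butyl ester A4. This road uses the identity of the two chains, needs no ketone protection and brings no hard nucleophile near the depside ester. On paper it is shorter and more convergent than the chosen plan, and that should be conceded. Its risks are concentrated in three places. Each benzylic chloride of A5 sits ortho to an ester carbonyl, the classical arrangement for phthalide formation; on ring A that closure would expel ring B. Two benzylic positions in one molecule invite reductive homocoupling to bibenzyls and oligomers, every coupling has to succeed twice, and zerovalent nickel is also able to insert into the C(acyl)–O bond of aryl esters, of which A5 has three. Preparing A5 requires benzylic halogenation of two orsellinate methyl groups. The end of the route must remove two aryl acetates in the presence of a third aryl ester, the depside bond, on a substrate whose ketones now condense onto the esters under base. Against the shorter count the chosen plan sets an endgame that is neutral and needs no selection among three aryl esters (hydrogenolysis), and a chain-forming event on ring A that makes the ester at the same time.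

**Alternative 3:** Ring A is cut at C1–C6 and traced to the open-chain triketo aryl ester A7, already attached to the ring B oxygen. Mild base would close it by aldol attack of chain C2 on the C7 ketone, and dehydration and enolisation would give the resorcylate A6 with both ring A phenols free. This is the biomimetic route, and it has two advantages over the chosen plan. The cyclisation type, a 3,5,7-triketo ester closing to a resorcylate, is established for alkyl esters, so it stands closer to precedent than the aryne step. Ring A also needs no protecting groups. Like the chosen plan it forms the depside oxygen–carbon bond with an unhindered acyl donor. The weakness is specific to this target: the ester in A7 is an aryl ester, a good leaving group placed in a chain that holds three enolisable ketones. Attack of the C5 enol oxygen on C1 gives a pyrone, and attack of C6 on C1 gives an acylphloroglucinol. Both expel the ring B phenoxide, and both are the known competitors of the aldol mode even with alkyl esters. Assembling A7 with its distal ketal is a multistep chain synthesis, and two ketals must later be hydrolysed next to free phenols. The chosen plan also has a phenoxide-loss channel, at alkoxide 20, but there the side path can return to the same product (see step 14), and the substitution pattern of ring A is fixed by the polarisation of the aryne, not by a choice among cyclisation modes. On precedent alone alternative 3 is the stronger road. The chosen plan is stronger on regiochemical certainty and on the stability of the intermediate it has to carry, an aryl malonamate against an aryl triketo ester.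

Key step: step 14

Remark on the chemistry: methyl orsellinate 1, hexanoyl chloride 4, Meldrum's acid 11 and 3,5-bis(benzyloxy)phenol 14 are taken as purchasable; amide 5 is made in step 3 so that nothing rests on its availability. The target is achiral; the only stereogenic carbons in the plan are the two transient ones of alkoxide 20, which forms as a mixture and is consumed.

## Route

Step 1
Reactants: 1 methyl orsellinate (methyl 2,4-dihydroxy-6-methylbenzoate)
Product: 2 methyl 4-(benzyloxy)-2-hydroxy-6-methylbenzoate
Conditions: BnBr (1.05 equiv), K2CO3, acetone, reflux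
Reagents that add atoms: benzyl bromide, BrCc1ccccc1
Why: Williamson etherification; the 2-hydroxyl is tied to the ester carbonyl by a hydrogen bond and is the weaker acid, so one equivalent of halide should go to O4.

Step 2
Reactants: 2 methyl 4-(benzyloxy)-2-hydroxy-6-methylbenzoate
Product: 3 methyl 4-(benzyloxy)-2-methoxy-6-methylbenzoate
Conditions: MeI, K2CO3, DMF, 50 °C
Reagents that add atoms: iodomethane, CI
Why: Williamson etherification of the remaining, hydrogen-bonded phenol, which needs the more polar solvent and gentle heating; nothing else in 2 is alkylated under carbonate.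

Step 3
Reactants: 4 hexanoyl chloride
Product: 5 N-methoxy-N-methylhexanamide
Conditions: MeNH(OMe)·HCl, Et3N (2.2 equiv), CH2Cl2, 0 °C to rt
Reagents that add atoms: N,O-dimethylhydroxylamine hydrochloride, CNOC.Cl
Why: N-acylation of the amine by an acid chloride (Weinreb amide formation), a standard reaction of a simple aliphatic acyl chloride.

Step 4
Reactants: 3 methyl 4-(benzyloxy)-2-methoxy-6-methylbenzoate; 5 N-methoxy-N-methylhexanamide
Product: 6 methyl 4-(benzyloxy)-2-methoxy-6-(2-oxoheptyl)benzoate
Conditions: LiN(iPr)2 (1.2 equiv), THF, −78 °C; then 5, −78 °C; aq. NH4Cl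
Reagents that add atoms: none
Why: Lateral (benzylic) lithiation of an ortho-toluate followed by acylation with a Weinreb amide; the chelated tetrahedral adduct prevents a second addition and keeps the ketone masked until the quench, so it cannot condense onto the neighbouring ester in the basic medium.

Step 5
Reactants: 6 methyl 4-(benzyloxy)-2-methoxy-6-(2-oxoheptyl)benzoate
Product: 7 methyl 4-(benzyloxy)-2-methoxy-6-[(2-pentyl-1,3-dioxolan-2-yl)methyl]benzoate
Conditions: (TMSOCH2)2, TMSOTf (cat.), CH2Cl2, −78 to −20 °C
Reagents that add atoms: 1,2-bis(trimethylsilyloxy)ethane, C[Si](C)(C)OCCO[Si](C)(C)C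
Why: Noyori ketalisation under aprotic conditions at low temperature, chosen over hot acid and glycol so that the enol of 6 is not given the chance to lactonise onto the ester.

Step 6
Reactants: 7 methyl 4-(benzyloxy)-2-methoxy-6-[(2-pentyl-1,3-dioxolan-2-yl)methyl]benzoate
Product: 8 4-(benzyloxy)-2-methoxy-6-[(2-pentyl-1,3-dioxolan-2-yl)methyl]benzoic acid
Conditions: KOH, DMSO–H2O, 90 °C; then cold 1 M HCl to pH 4
Reagents that add atoms: potassium hydroxide, [K+].[OH-]
Why: Saponification of a di-ortho-substituted benzoate, which needs hydroxide in a dipolar aprotic medium; the dioxolane and the benzyl ether are inert to base, and the acidification is kept cold and mild to spare the ketal.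

Step 7
Reactants: 8 4-(benzyloxy)-2-methoxy-6-[(2-pentyl-1,3-dioxolan-2-yl)methyl]benzoic acid
Product: 9 4-hydroxy-2-methoxy-6-[(2-pentyl-1,3-dioxolan-2-yl)methyl]benzoic acid
Conditions: H2 (1 atm), 10% Pd/C, EtOAc, rt
Reagents that add atoms: none
Why: Hydrogenolysis of the aryl benzyl ether under neutral conditions; the ketal and the carboxylic acid are untouched, and the product is used without heating to avoid decarboxylation.

Step 8
Reactants: 9 4-hydroxy-2-methoxy-6-[(2-pentyl-1,3-dioxolan-2-yl)methyl]benzoic acid
Product: 10 benzyl 4-hydroxy-2-methoxy-6-[(2-pentyl-1,3-dioxolan-2-yl)methyl]benzoate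
Conditions: BnBr (1.0 equiv), KHCO3, DMF, rt
Reagents that add atoms: benzyl bromide, BrCc1ccccc1
Why: O-alkylation of a carboxylate; hydrogencarbonate ionises the acid but not the phenol, so the benzyl group should go to the carboxyl oxygen only.

Step 9
Reactants: 11 Meldrum's acid (2,2-dimethyl-1,3-dioxane-4,6-dione)
Product: 12 3-[methoxy(methyl)amino]-3-oxopropanoic acid
Conditions: MeNH(OMe)·HCl, Et3N (1.0 equiv), MeCN, 70 °C
Reagents that add atoms: N,O-dimethylhydroxylamine hydrochloride, CNOC.Cl
Why: Aminolysis of Meldrum's acid: the amine opens one acyl–oxygen bond and acetone is lost, leaving the malonic half-amide; only one equivalent of base is used so that the acidic CH2 of 11 is not converted into its unreactive anion.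

Step 10
Reactants: 10 benzyl 4-hydroxy-2-methoxy-6-[(2-pentyl-1,3-dioxolan-2-yl)methyl]benzoate; 12 3-[methoxy(methyl)amino]-3-oxopropanoic acid
Product: 13 benzyl 2-methoxy-4-({3-[methoxy(methyl)amino]-3-oxopropanoyl}oxy)-6-[(2-pentyl-1,3-dioxolan-2-yl)methyl]benzoate
Conditions: DCC, DMAP (cat.), CH2Cl2, 0 °C to rt
Reagents that add atoms: none
Why: Steglich esterification; malonic half-acids are activated readily by carbodiimides (in part through the acylketene), and the acyl carbon is unhindered, so the weakly nucleophilic phenol should be acylated under neutral conditions that spare the ketal.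

Step 11
Reactants: 14 3,5-bis(benzyloxy)phenol
Product: 15 3,5-bis(benzyloxy)-2-bromophenol
Conditions: NBS (1.0 equiv), CH2Cl2, −78 °C to rt
Reagents that add atoms: N-bromosuccinimide, O=C1CCC(=O)N1Br
Why: Electrophilic bromination of a phloroglucinol ether; in a non-polar solvent at low temperature the hydroxyl directs the reagent to its ortho position, which is also the less crowded of the two kinds of free site and is statistically doubled.

Step 12
Reactants: 15 3,5-bis(benzyloxy)-2-bromophenol
Product: 16 [3,5-bis(benzyloxy)-2-bromophenoxy]trimethylsilane
Conditions: (Me3Si)2NH, THF, 70 °C; evaporate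
Reagents that add atoms: hexamethyldisilazane, C[Si](C)(C)N[Si](C)(C)C
Why: O-silylation of a phenol with a silazane, which gives only ammonia as by-product and lets the crude silyl ether go on after evaporation.

Step 13
Reactants: 16 [3,5-bis(benzyloxy)-2-bromophenoxy]trimethylsilane
Product: 18 3,5-bis(benzyloxy)-2-(trimethylsilyl)phenyl trifluoromethanesulfonate, via lithium 2-silylphenolate 17 (not isolated)
Conditions: n-BuLi, THF, −100 to −80 °C; then Tf2O, −100 °C to rt
Reagents that add atoms: trifluoromethanesulfonic anhydride, O=S(=O)(OS(=O)(=O)C(F)(F)F)C(F)(F)F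
Why: Bromine–lithium exchange is followed by a retro-Brook 1,3 shift of silicon from oxygen to the lithiated carbon, and the phenolate 17 is sulfonylated in the same flask; this is the standard entry to ortho-silyl aryl triflates, and the exchange at −100 °C is far faster than any attack of the base on the benzyl ethers.

Step 14
Reactants: 13 benzyl 2-methoxy-4-({3-[methoxy(methyl)amino]-3-oxopropanoyl}oxy)-6-[(2-pentyl-1,3-dioxolan-2-yl)methyl]benzoate; 18 3,5-bis(benzyloxy)-2-(trimethylsilyl)phenyl trifluoromethanesulfonate
Product: 21 benzyl 4-[(2,4-bis(benzyloxy)-6-{2-[methoxy(methyl)amino]-2-oxoethyl}benzoyl)oxy]-2-methoxy-6-[(2-pentyl-1,3-dioxolan-2-yl)methyl]benzoate, via aryne 19 (not isolated), via cesium benzocyclobutenolate 20 (not isolated)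
Conditions: CsF (3 equiv), MeCN, 40 °C, 18 (1.5 equiv) added slowly
Reagents that add atoms: none
Why: Proposed new method: fluoride removes the silyl group of 18 and triflate leaves to give aryne 19, while fluoride and the anions of the cycle deprotonate the doubly activated CH2 of 13. The carbanion adds to the aryne carbon meta to the flanking benzyloxy group, because that oxygen withdraws inductively and distorts the aryne so that negative charge builds up on the carbon next to it. The aryl anion placed there attacks the aryl ester carbonyl (4-exo-trig) and not the less electrophilic Weinreb amide carbonyl, giving the benzocyclobutenolate 20. Strain-driven C–C cleavage of 20 releases the amide enolate, which is protonated by a further molecule of 13, so that in sum the aryne has inserted into the CH2–C(=O)OAr bond and both the C6–CH2 and the C1–C(=O) bonds of ring A are formed. The closest known reaction type is the fluoride-induced acyl-alkylation of arynes by beta-keto esters and the related insertion into dialkyl malonates, in which a ketone or an alkoxycarbonyl group migrates; an aryloxycarbonyl group paired with an amide has not been used. No ring remains in the product and no stereocentre is formed, since the two centres of 20 are lost on ring opening. The step needs three selectivities: the site of addition, set by the 3-benzyloxy group; the choice of carbonyl, set by the electrophilicity gap between aryl ester and Weinreb amide; and ring opening of 20 in preference to loss of the ring B phenoxide. If the phenoxide is lost, the benzocyclobutenone formed can be reopened by that same phenoxide at its strained carbonyl towards the amide-stabilised benzylic anion, which also leads to 21.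

Step 15
Reactants: 21 benzyl 4-[(2,4-bis(benzyloxy)-6-{2-[methoxy(methyl)amino]-2-oxoethyl}benzoyl)oxy]-2-methoxy-6-[(2-pentyl-1,3-dioxolan-2-yl)methyl]benzoate
Product: 22 benzyl 4-{[2,4-bis(benzyloxy)-6-(2-oxoheptyl)benzoyl]oxy}-2-methoxy-6-[(2-pentyl-1,3-dioxolan-2-yl)methyl]benzoate
Conditions: n-C5H11MgBr (2 equiv), THF, −78 to −20 °C; aq. NH4Cl at −20 °C
Reagents that add atoms: pentylmagnesium bromide, CCCCC[Mg]Br
Why: Weinreb ketone synthesis; the magnesium chelate stops the reaction at the ketone stage and releases it only on quench, and both esters are di-ortho-substituted benzoates, which are far slower toward a Grignard reagent at low temperature than the unhindered amide.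

Step 16
Reactants: 22 benzyl 4-{[2,4-bis(benzyloxy)-6-(2-oxoheptyl)benzoyl]oxy}-2-methoxy-6-[(2-pentyl-1,3-dioxolan-2-yl)methyl]benzoate
Product: 23 benzyl 4-{[2,4-bis(benzyloxy)-6-(2-oxoheptyl)benzoyl]oxy}-2-methoxy-6-(2-oxoheptyl)benzoate
Conditions: 1 M aq. HCl, THF, 0 °C to rt
Reagents that add atoms: water, O
Why: Acid hydrolysis of a dialkyl ketone dioxolane; dilute acid at or below room temperature should not open hindered benzoate esters, and the ring B carboxyl is still a benzyl ester, the form least prone to close onto the new ketone.

Step 17
Reactants: 23 benzyl 4-{[2,4-bis(benzyloxy)-6-(2-oxoheptyl)benzoyl]oxy}-2-methoxy-6-(2-oxoheptyl)benzoate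
Product: 24 arthonioic acid (4-{[2,4-dihydroxy-6-(2-oxoheptyl)benzoyl]oxy}-2-methoxy-6-(2-oxoheptyl)benzoic acid)
Conditions: H2 (1 atm), 10% Pd/C, EtOAc, rt
Reagents that add atoms: none
Why: Hydrogenolysis of two aryl benzyl ethers and one benzyl ester in a neutral medium; aliphatic ketones and the aryl ester are not reduced under these conditions, so the target is released without acid or base.

## Compound list

1 | methyl orsellinate (methyl 2,4-dihydroxy-6-methylbenzoate) | COC(=O)c1c(C)cc(O)cc1O | starting material
2 | methyl 4-(benzyloxy)-2-hydroxy-6-methylbenzoate | COC(=O)c1c(C)cc(OCc2ccccc2)cc1O | intermediate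
3 | methyl 4-(benzyloxy)-2-methoxy-6-methylbenzoate | COC(=O)c1c(C)cc(OCc2ccccc2)cc1OC | intermediate
4 | hexanoyl chloride | CCCCCC(Cl)=O | starting material
5 | N-methoxy-N-methylhexanamide | CCCCCC(=O)N(C)OC | intermediate
6 | methyl 4-(benzyloxy)-2-methoxy-6-(2-oxoheptyl)benzoate | CCCCCC(=O)Cc1cc(OCc2ccccc2)cc(OC)c1C(=O)OC | intermediate
7 | methyl 4-(benzyloxy)-2-methoxy-6-[(2-pentyl-1,3-dioxolan-2-yl)methyl]benzoate | CCCCCC1(Cc2cc(OCc3ccccc3)cc(OC)c2C(=O)OC)OCCO1 | intermediate
8 | 4-(benzyloxy)-2-methoxy-6-[(2-pentyl-1,3-dioxolan-2-yl)methyl]benzoic acid | CCCCCC1(Cc2cc(OCc3ccccc3)cc(OC)c2C(=O)O)OCCO1 | intermediate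
9 | 4-hydroxy-2-methoxy-6-[(2-pentyl-1,3-dioxolan-2-yl)methyl]benzoic acid | CCCCCC1(Cc2cc(O)cc(OC)c2C(=O)O)OCCO1 | intermediate
10 | benzyl 4-hydroxy-2-methoxy-6-[(2-pentyl-1,3-dioxolan-2-yl)methyl]benzoate | CCCCCC1(Cc2cc(O)cc(OC)c2C(=O)OCc2ccccc2)OCCO1 | intermediate
11 | Meldrum's acid (2,2-dimethyl-1,3-dioxane-4,6-dione) | CC1(C)OC(=O)CC(=O)O1 | starting material
12 | 3-[methoxy(methyl)amino]-3-oxopropanoic acid | CON(C)C(=O)CC(=O)O | intermediate
13 | benzyl 2-methoxy-4-({3-[methoxy(methyl)amino]-3-oxopropanoyl}oxy)-6-[(2-pentyl-1,3-dioxolan-2-yl)methyl]benzoate | CON(C)C(=O)CC(=O)Oc1cc(CC2(CCCCC)OCCO2)c(C(=O)OCc2ccccc2)c(OC)c1 | intermediate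
14 | 3,5-bis(benzyloxy)phenol | Oc1cc(OCc2ccccc2)cc(OCc2ccccc2)c1 | starting material
15 | 3,5-bis(benzyloxy)-2-bromophenol | Oc1cc(OCc2ccccc2)cc(OCc2ccccc2)c1Br | intermediate
16 | [3,5-bis(benzyloxy)-2-bromophenoxy]trimethylsilane | C[Si](C)(C)Oc1cc(OCc2ccccc2)cc(OCc2ccccc2)c1Br | intermediate
17 | lithium 3,5-bis(benzyloxy)-2-(trimethylsilyl)phenolate | [Li+].[O-]c1cc(OCc2ccccc2)cc(OCc2ccccc2)c1[Si](C)(C)C | intermediate (not isolated)
18 | 3,5-bis(benzyloxy)-2-(trimethylsilyl)phenyl trifluoromethanesulfonate | C[Si](C)(C)c1c(OCc2ccccc2)cc(OCc2ccccc2)cc1OS(=O)(=O)C(F)(F)F | intermediate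
19 | 3,5-bis(benzyloxy)benzyne (3,5-bis(benzyloxy)-1,2-didehydrobenzene) | C1#CC(OCc2ccccc2)=CC(OCc2ccccc2)=C1 | intermediate (not isolated)
20 | cesium 3,5-bis(benzyloxy)-7-(ring B aryloxy)-8-[methoxy(methyl)carbamoyl]bicyclo[4.2.0]octa-1,3,5-trien-7-olate (ring B aryl as in 10; both sp3 centres unassigned) | [Cs+].[O-]C1(Oc2cc(CC3(CCCCC)OCCO3)c(C(=O)OCc3ccccc3)c(OC)c2)C(C(=O)N(C)OC)c2cc(OCc3ccccc3)cc(OCc3ccccc3)c21 | intermediate (not isolated)
21 | benzyl 4-[(2,4-bis(benzyloxy)-6-{2-[methoxy(methyl)amino]-2-oxoethyl}benzoyl)oxy]-2-methoxy-6-[(2-pentyl-1,3-dioxolan-2-yl)methyl]benzoate | CON(C)C(=O)Cc1cc(OCc2ccccc2)cc(OCc2ccccc2)c1C(=O)Oc1cc(CC2(CCCCC)OCCO2)c(C(=O)OCc2ccccc2)c(OC)c1 | intermediate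
22 | benzyl 4-{[2,4-bis(benzyloxy)-6-(2-oxoheptyl)benzoyl]oxy}-2-methoxy-6-[(2-pentyl-1,3-dioxolan-2-yl)methyl]benzoate | CCCCCC(=O)Cc1cc(OCc2ccccc2)cc(OCc2ccccc2)c1C(=O)Oc1cc(CC2(CCCCC)OCCO2)c(C(=O)OCc2ccccc2)c(OC)c1 | intermediate
23 | benzyl 4-{[2,4-bis(benzyloxy)-6-(2-oxoheptyl)benzoyl]oxy}-2-methoxy-6-(2-oxoheptyl)benzoate | CCCCCC(=O)Cc1cc(OCc2ccccc2)cc(OCc2ccccc2)c1C(=O)Oc1cc(CC(=O)CCCCC)c(C(=O)OCc2ccccc2)c(OC)c1 | intermediate
24 | arthonioic acid | CCCCCC(=O)Cc1cc(O)cc(O)c1C(=O)Oc1cc(CC(=O)CCCCC)c(C(=O)O)c(OC)c1 | target

## Step count and risks

Total: 17 steps. Longest linear sequence: 12 steps from methyl orsellinate 1 (steps 1, 2, 4, 5, 6, 7, 8, 10, 14, 15, 16, 17). The aryne line (steps 11 to 13), the malonic half-amide (step 9) and amide 5 (step 3) are side branches.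

**Step 14** is the key step and the only one beyond known chemistry. Three processes could divert it.
- The ring B phenoxide may be lost, by elimination from the malonate carbanion to a ketene or by collapse of 20, and then captured by the aryne as a diaryl ether.
- The aryl anion may be protonated before it reaches the ester carbonyl, which leaves plain alpha-arylation without acyl transfer.
- The amide enolate released from 20 may close through oxygen onto the new aryl ester with loss of ring B.

All three follow from the feature that makes the substrate useful: an activated aryl ester beside an acidic CH2.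

The fallback uses known chemistry only and makes the depside bond by classical esterification of a ring A acid. It sets out from 1, which is benzylated at both oxygens (excess BnBr, K2CO3, DMF) to methyl 2,4-bis(benzyloxy)-6-methylbenzoate F1. Lateral lithiation and acylation with 5, as in step 4, should give methyl 2,4-bis(benzyloxy)-6-(2-oxoheptyl)benzoate F2. Ketalisation as in step 5 gives methyl 2,4-bis(benzyloxy)-6-[(2-pentyl-1,3-dioxolan-2-yl)methyl]benzoate F3, and saponification as in step 6 gives 2,4-bis(benzyloxy)-6-[(2-pentyl-1,3-dioxolan-2-yl)methyl]benzoic acid F4. Coupling of this acid with phenol 10 (DCC, DMAP, CH2Cl2) gives benzyl 4-({2,4-bis(benzyloxy)-6-[(2-pentyl-1,3-dioxolan-2-yl)methyl]benzoyl}oxy)-2-methoxy-6-[(2-pentyl-1,3-dioxolan-2-yl)methyl]benzoate F5. Hydrolysis of both dioxolanes (1 M HCl, THF) brings the route back at 23. This path contains the slow hindered acylation that the key step avoids, and so it is held in reserve.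

**Step 15.** The Grignard reagent may act as a base on the CH2 between the ring and the amide, which returns starting material or lets the enolate close onto the aryl ester. On warming it may also add to the depside carbonyl. The fallback changes the nucleophile class and the order of events. From 21, lithium pent-1-ynide (1-pentyne, n-BuLi, THF, −78 °C) is a far weaker base than an alkylmagnesium and should give the ynone benzyl 4-{[2,4-bis(benzyloxy)-6-(2-oxohept-3-yn-1-yl)benzoyl]oxy}-2-methoxy-6-[(2-pentyl-1,3-dioxolan-2-yl)methyl]benzoate F6. Ketal hydrolysis as in step 16 gives benzyl 4-{[2,4-bis(benzyloxy)-6-(2-oxohept-3-yn-1-yl)benzoyl]oxy}-2-methoxy-6-(2-oxoheptyl)benzoate F7. The final hydrogenation then saturates the triple bond while it removes the benzyl groups, and the route is rejoined at 24.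

**Step 16.** Under acid the enol of the new ring A ketone may lactonise onto the depside carbonyl and release the ring B phenol (isocoumarin formation); the same closure is possible, more slowly, on the ring B benzyl ester. The fallback reverses the endgame and drops the mineral acid. From 22, hydrogenolysis first (H2, Pd/C, EtOAc) gives 4-{[2,4-dihydroxy-6-(2-oxoheptyl)benzoyl]oxy}-2-methoxy-6-[(2-pentyl-1,3-dioxolan-2-yl)methyl]benzoic acid F8. Its dioxolane is then hydrolysed in warm aqueous THF with the neighbouring ring B carboxyl as the only acid present (intramolecular general acid catalysis), giving 24.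

**Step 4.** The benzylic anion of 3 may add to the ester of a second molecule of 3 (self-condensation), or lateral deprotonation of the electron-rich toluate may be incomplete. The fallback removes the electrophilic ester before metalation. From 3, saponification (KOH, DMSO–H2O) gives 4-(benzyloxy)-2-methoxy-6-methylbenzoic acid F9. Its dianion (2.2 equiv LiN(iPr)2, THF, −78 °C), which carries no acceptor carbonyl, is acylated with 5 to give 4-(benzyloxy)-2-methoxy-6-(2-oxoheptyl)benzoic acid F10. Methylation of the carboxylate (MeI, KHCO3, DMF) returns to 6.

**Step 11.** Bromination may go para to the hydroxyl, at the carbon between the two benzyloxy groups, or go twice, since all three free positions are activated by three oxygens. The fallback places the silyl group by directed metalation in place of halogenation. From 14, isopropyl isocyanate and Et3N give 3,5-bis(benzyloxy)phenyl isopropylcarbamate F11. N-Silylation in the flask (TMSOTf, TMEDA), ortho-lithiation between the carbamate and the benzyloxy group (n-BuLi, TMEDA, Et2O, −78 °C) and quench with Me3SiCl give 3,5-bis(benzyloxy)-2-(trimethylsilyl)phenyl isopropylcarbamate F12. Cleavage of the carbamate with Et2NH and DBU, followed by PhNTf2 in the same flask, gives 18, so that 15, 16 and 17 are bypassed.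

## Further compounds

F1 | step 14 | methyl 2,4-bis(benzyloxy)-6-methylbenzoate | COC(=O)c1c(C)cc(OCc2ccccc2)cc1OCc1ccccc1
F2 | step 14 | methyl 2,4-bis(benzyloxy)-6-(2-oxoheptyl)benzoate | CCCCCC(=O)Cc1cc(OCc2ccccc2)cc(OCc2ccccc2)c1C(=O)OC
F3 | step 14 | methyl 2,4-bis(benzyloxy)-6-[(2-pentyl-1,3-dioxolan-2-yl)methyl]benzoate | CCCCCC1(Cc2cc(OCc3ccccc3)cc(OCc3ccccc3)c2C(=O)OC)OCCO1
F4 | step 14 | 2,4-bis(benzyloxy)-6-[(2-pentyl-1,3-dioxolan-2-yl)methyl]benzoic acid | CCCCCC1(Cc2cc(OCc3ccccc3)cc(OCc3ccccc3)c2C(=O)O)OCCO1
F5 | step 14 | benzyl 4-({2,4-bis(benzyloxy)-6-[(2-pentyl-1,3-dioxolan-2-yl)methyl]benzoyl}oxy)-2-methoxy-6-[(2-pentyl-1,3-dioxolan-2-yl)methyl]benzoate | CCCCCC1(Cc2cc(OCc3ccccc3)cc(OCc3ccccc3)c2C(=O)Oc2cc(CC3(CCCCC)OCCO3)c(C(=O)OCc3ccccc3)c(OC)c2)OCCO1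
F6 | step 15 | benzyl 4-{[2,4-bis(benzyloxy)-6-(2-oxohept-3-yn-1-yl)benzoyl]oxy}-2-methoxy-6-[(2-pentyl-1,3-dioxolan-2-yl)methyl]benzoate | CCCC#CC(=O)Cc1cc(OCc2ccccc2)cc(OCc2ccccc2)c1C(=O)Oc1cc(CC2(CCCCC)OCCO2)c(C(=O)OCc2ccccc2)c(OC)c1
F7 | step 15 | benzyl 4-{[2,4-bis(benzyloxy)-6-(2-oxohept-3-yn-1-yl)benzoyl]oxy}-2-methoxy-6-(2-oxoheptyl)benzoate | CCCC#CC(=O)Cc1cc(OCc2ccccc2)cc(OCc2ccccc2)c1C(=O)Oc1cc(CC(=O)CCCCC)c(C(=O)OCc2ccccc2)c(OC)c1
F8 | step 16 | 4-{[2,4-dihydroxy-6-(2-oxoheptyl)benzoyl]oxy}-2-methoxy-6-[(2-pentyl-1,3-dioxolan-2-yl)methyl]benzoic acid | CCCCCC(=O)Cc1cc(O)cc(O)c1C(=O)Oc1cc(CC2(CCCCC)OCCO2)c(C(=O)O)c(OC)c1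
F9 | step 4 | 4-(benzyloxy)-2-methoxy-6-methylbenzoic acid | Cc1cc(OCc2ccccc2)cc(OC)c1C(=O)O
F10 | step 4 | 4-(benzyloxy)-2-methoxy-6-(2-oxoheptyl)benzoic acid | CCCCCC(=O)Cc1cc(OCc2ccccc2)cc(OC)c1C(=O)O
F11 | step 11 | 3,5-bis(benzyloxy)phenyl isopropylcarbamate | CC(C)NC(=O)Oc1cc(OCc2ccccc2)cc(OCc2ccccc2)c1
F12 | step 11 | 3,5-bis(benzyloxy)-2-(trimethylsilyl)phenyl isopropylcarbamate | CC(C)NC(=O)Oc1cc(OCc2ccccc2)cc(OCc2ccccc2)c1[Si](C)(C)C
A1 | alternative 1 | racemic trans benzyl 2,4-dioxo-6-[(2-pentyl-1,3-dioxolan-2-yl)methyl]cyclohexane-1-carboxylate (one enantiomer drawn) | O=C1CC(=O)[C@H](C(=O)OCc2ccccc2)[C@@H](CC2(CCCCC)OCCO2)C1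
A2 | alternative 1 | (E)-5-(2-pentyl-1,3-dioxolan-2-yl)pent-3-en-2-one | CC(=O)/C=C/CC1(CCCCC)OCCO1
A3 | alternative 1 | dibenzyl malonate | O=C(CC(=O)OCc1ccccc1)OCc1ccccc1
A4 | alternative 2 | tert-butyl 4-{[2,4-diacetoxy-6-(2-oxoheptyl)benzoyl]oxy}-2-methoxy-6-(2-oxoheptyl)benzoate | CCCCCC(=O)Cc1cc(OC(C)=O)cc(OC(C)=O)c1C(=O)Oc1cc(CC(=O)CCCCC)c(C(=O)OC(C)(C)C)c(OC)c1
A5 | alternative 2 | tert-butyl 4-{[2,4-diacetoxy-6-(chloromethyl)benzoyl]oxy}-6-(chloromethyl)-2-methoxybenzoate | CC(=O)Oc1cc(CCl)c(C(=O)Oc2cc(CCl)c(C(=O)OC(C)(C)C)c(OC)c2)c(OC(C)=O)c1
A6 | alternative 3 | benzyl 4-({2,4-dihydroxy-6-[(2-pentyl-1,3-dioxolan-2-yl)methyl]benzoyl}oxy)-2-methoxy-6-[(2-pentyl-1,3-dioxolan-2-yl)methyl]benzoate | CCCCCC1(Cc2cc(O)cc(O)c2C(=O)Oc2cc(CC3(CCCCC)OCCO3)c(C(=O)OCc3ccccc3)c(OC)c2)OCCO1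
A7 | alternative 3 | benzyl 2-methoxy-6-[(2-pentyl-1,3-dioxolan-2-yl)methyl]-4-{[3,5,7-trioxo-8-(2-pentyl-1,3-dioxolan-2-yl)octanoyl]oxy}benzoate | CCCCCC1(CC(=O)CC(=O)CC(=O)CC(=O)Oc2cc(CC3(CCCCC)OCCO3)c(C(=O)OCc3ccccc3)c(OC)c2)OCCO1
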